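**Retrosynthetic overview**

1. Target 15 comes from 14 by global desilylation. 14 is assembled by forming C2–C1′ in a catalytic enantioselective, decarboxylative Friedel–Crafts-type conjugate addition of the free chromenol 12 (ring B with its fused pyran) to chromone-3-carboxylic acid 9 (rings A and C, side chain in place).
2. Enabling feature: C1′ of ring B (C6 of the 2H-chromene) lies ortho to the free 2′-OH and para to the pyran oxygen, so it is the most nucleophilic C–H of that ring. C2 of ring C is the β-carbon of the C2=C3–C4=O vinylogous ester at the chromone oxidation level. A CO2H group at C3 raises its electrophilicity, anchors the catalyst and leaves as CO2 in the same operation.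
3. 9 comes from 3-iodochromone 7, enaminone 6 and acetophenone 5, which is made from 2,4,6-trihydroxyacetophenone 1 by C-prenylation, 4,6-bis-silylation and Mukaiyama hydration. 12 comes from resorcinol 10 and 3-methylbut-2-enal 11.
4. Ring order: ring A is bought; ring C is closed in step 5 (iodocyclisation); the pyran ring on ring B is closed in step 7 (chromenylation); the key step then joins the two bicycles and sets C2, the only stereocentre.

Key step: step 8

Remark: the stereodescriptor of the target corresponds to (2S). Which pseudo-enantiomer of the cinchona catalyst gives (2S) is not predicted here and is to be fixed by a test reaction.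

**Route**

Step 1
Reactants: 1 2,4,6-trihydroxyacetophenone; 2 1-bromo-3-methylbut-2-ene (prenyl bromide)
Product: 3 1-[2,4,6-trihydroxy-3-(3-methylbut-2-en-1-yl)phenyl]ethan-1-one
Conditions: DBU (1.0 equiv), 2 (1.0 equiv), THF, 0 °C to rt
Reagents that add atoms: none
Why: Base-mediated C-prenylation of a phloroglucinol-type phenol (the ambident phenoxide is alkylated on carbon by the soft allylic bromide); the two free ring positions of 1 are equivalent, so mono-alkylation gives one regioisomer and over-alkylation is limited by stoichiometry.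

Step 2
Reactants: 3 1-[2,4,6-trihydroxy-3-(3-methylbut-2-en-1-yl)phenyl]ethan-1-one
Product: 4 1-[2-hydroxy-3-(3-methylbut-2-en-1-yl)-4,6-bis(triisopropylsilyloxy)phenyl]ethan-1-one
Conditions: TIPSCl (2.1 equiv), imidazole, DMF, 0 °C to rt
Reagents that add atoms: triisopropylsilyl chloride, CC(C)[Si](Cl)(C(C)C)C(C)C
Why: Phenol silylation with site selection by sterics and hydrogen bonding: the unchelated 4-OH reacts first and, of the two ortho-hydroxyls, the one next to the ring C–H is silylated, while the OH wedged between the acetyl and prenyl groups stays as the chelated free phenol.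

Step 3
Reactants: 4 1-[2-hydroxy-3-(3-methylbut-2-en-1-yl)-4,6-bis(triisopropylsilyloxy)phenyl]ethan-1-one
Product: 5 1-[2-hydroxy-3-(3-hydroxy-3-methylbutyl)-4,6-bis(triisopropylsilyloxy)phenyl]ethan-1-one
Conditions: Co(acac)2 (20 mol%), PhSiH3, O2 (1 atm), THF/i-PrOH, rt; aq. Na2S2O3
Reagents that add atoms: dioxygen, O=O
Why: Mukaiyama hydration (cobalt-hydride hydrogen-atom transfer to the trisubstituted alkene, trapping of the tertiary radical by O2, reduction of the peroxide) should give the Markovnikov tertiary alcohol under neutral conditions that spare the ketone, the silyl ethers and the chelated phenol, whereas acid or mercury(II) would draw the ortho-OH into chroman formation.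

Step 4
Reactants: 5 1-[2-hydroxy-3-(3-hydroxy-3-methylbutyl)-4,6-bis(triisopropylsilyloxy)phenyl]ethan-1-one
Product: 6 (E)-3-(dimethylamino)-1-[2-hydroxy-3-(3-hydroxy-3-methylbutyl)-4,6-bis(triisopropylsilyloxy)phenyl]prop-2-en-1-one
Conditions: DMF-DMA (3 equiv), toluene, 80 °C
Reagents that add atoms: N,N-dimethylformamide dimethyl acetal, COC(OC)N(C)C
Why: Condensation of the methyl ketone with the amide acetal gives the (E)-enaminone, the standard first stage of chromone synthesis from 2-hydroxyacetophenones.

Step 5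
Reactants: 6 (E)-3-(dimethylamino)-1-[2-hydroxy-3-(3-hydroxy-3-methylbutyl)-4,6-bis(triisopropylsilyloxy)phenyl]prop-2-en-1-one
Product: 7 8-(3-hydroxy-3-methylbutyl)-3-iodo-5,7-bis(triisopropylsilyloxy)-4H-chromen-4-one
Conditions: I2 (1.2 equiv), CHCl3, rt; aq. Na2S2O3
Reagents that add atoms: iodine, II
Why: Iodocyclisation of a 2-hydroxyaryl enaminone: iodination at the α-carbon, 6-exo-trig attack of the phenol oxygen on the iminium carbon and loss of dimethylamine close ring C as the 3-iodochromone; only the oxygen flanked by the side chain is free, so the 8-alkyl isomer alone can form.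

Step 6
Reactants: 7 8-(3-hydroxy-3-methylbutyl)-3-iodo-5,7-bis(triisopropylsilyloxy)-4H-chromen-4-one
Product: 9 8-(3-hydroxy-3-methylbutyl)-4-oxo-5,7-bis(triisopropylsilyloxy)-4H-chromene-3-carboxylic acid, via bis-chloromagnesium species 8 (not isolated)
Conditions: i-PrMgCl·LiCl (2.1 equiv), THF, −40 °C; CO2 (g), −40 to 0 °C; cold 1 M HCl
Reagents that add atoms: carbon dioxide, O=C=O
Why: Iodine–magnesium exchange at the carbonyl-activated C(sp2)–I bond with the turbo-Grignard reagent (the first equivalent deprotonates the tertiary alcohol) followed by carboxylation with CO2; the low temperature should suppress addition to the pyranone and ring fragmentation.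

Step 7
Reactants: 10 resorcinol; 11 3-methylbut-2-enal
Product: 12 2,2-dimethyl-2H-chromen-7-ol
Conditions: pyridine, 140 °C (sealed tube)
Reagents that add atoms: none
Why: Formal [3+3] chromenylation of a phenol with an enal (aldol-type ortho C-alkylation, dehydration and oxa-6π electrocyclisation); attack at C4 of resorcinol, para to one OH, should give the 7-hydroxy isomer as the main product, separable from the minor 5-hydroxy isomer.

Step 8
Reactants: 9 8-(3-hydroxy-3-methylbutyl)-4-oxo-5,7-bis(triisopropylsilyloxy)-4H-chromene-3-carboxylic acid; 12 2,2-dimethyl-2H-chromen-7-ol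
Product: 14 (2S)-8-(3-hydroxy-3-methylbutyl)-2-(7-hydroxy-2,2-dimethyl-2H-chromen-6-yl)-5,7-bis(triisopropylsilyloxy)chroman-4-one, via β-keto acid adduct 13 (not isolated)
Conditions: quinine-derived 3,5-bis(trifluoromethyl)phenyl squaramide (10 mol%; the quinidine-derived pseudo-enantiomer if the sense of induction demands it), 12 (1.3 equiv), THF, 25 °C
Reagents that add atoms: none
Why: Proposed new method: the quinuclidine nitrogen of the bifunctional catalyst hydrogen-bonds to the OH of 12 and raises the nucleophilicity of its ortho carbon C6, while the squaramide N–H pair binds the carboxyl/C4 carbonyl of 9, whose C2 is the β-carbon of both the ketone and the acid; Friedel–Crafts-type conjugate addition of C6 to C2 and re-aromatisation give β-keto acid 13, which loses CO2 at once, so that the addition becomes irreversible and the activating group removes itself. The closest known reaction types are the squaramide-catalysed enantioselective decarboxylative Michael additions of carbon acids to chromone-3-carboxylic acids and the amine–squaramide-catalysed asymmetric ortho-Friedel–Crafts alkylations of sesamol and naphthols; their combination, a phenol C–H donor on this acceptor, is the untested part. No ring is closed. The C2 stereocentre is set by the catalyst, which holds both partners in a hydrogen-bonded ternary complex and exposes one face of the planar acceptor; the pseudo-enantiomer that leads to (2S) is used. The step needs C- over O-alkylation (O-adducts should revert by retro-oxa-Michael reaction before they decarboxylate), attack through C6 and not C8 (C8 is flanked by two oxygens), and an intact chromene C3=C4 bond and tertiary alcohol, which the acid-free, metal-free medium secures.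

Step 9
Reactants: 14 (2S)-8-(3-hydroxy-3-methylbutyl)-2-(7-hydroxy-2,2-dimethyl-2H-chromen-6-yl)-5,7-bis(triisopropylsilyloxy)chroman-4-one
Product: 15 (2S)-5,7-dihydroxy-8-(3-hydroxy-3-methylbutyl)-2-(7-hydroxy-2,2-dimethyl-2H-chromen-6-yl)chroman-4-one (CNP0423488.1)
Conditions: TBAF (2.5 equiv), AcOH (2.5 equiv), THF, 0 °C
Reagents that add atoms: none
Why: Fluoride-mediated cleavage of the two aryl silyl ethers; buffering with acetic acid keeps the medium near neutral so that the flavanone does not open by retro-oxa-Michael reaction (which would racemise C2), and the chromene and the tertiary alcohol are inert.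

**Compound list**

1 | 2,4,6-trihydroxyacetophenone | CC(=O)c1c(O)cc(O)cc1O | starting material
2 | 1-bromo-3-methylbut-2-ene (prenyl bromide) | CC(C)=CCBr | starting material
3 | 1-[2,4,6-trihydroxy-3-(3-methylbut-2-en-1-yl)phenyl]ethan-1-one | CC(=O)c1c(O)cc(O)c(CC=C(C)C)c1O | intermediate
4 | 1-[2-hydroxy-3-(3-methylbut-2-en-1-yl)-4,6-bis(triisopropylsilyloxy)phenyl]ethan-1-one | CC(=O)c1c(O[Si](C(C)C)(C(C)C)C(C)C)cc(O[Si](C(C)C)(C(C)C)C(C)C)c(CC=C(C)C)c1O | intermediate
5 | 1-[2-hydroxy-3-(3-hydroxy-3-methylbutyl)-4,6-bis(triisopropylsilyloxy)phenyl]ethan-1-one | CC(=O)c1c(O[Si](C(C)C)(C(C)C)C(C)C)cc(O[Si](C(C)C)(C(C)C)C(C)C)c(CCC(C)(C)O)c1O | intermediate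
6 | (E)-3-(dimethylamino)-1-[2-hydroxy-3-(3-hydroxy-3-methylbutyl)-4,6-bis(triisopropylsilyloxy)phenyl]prop-2-en-1-one | CN(C)/C=C/C(=O)c1c(O[Si](C(C)C)(C(C)C)C(C)C)cc(O[Si](C(C)C)(C(C)C)C(C)C)c(CCC(C)(C)O)c1O | intermediate
7 | 8-(3-hydroxy-3-methylbutyl)-3-iodo-5,7-bis(triisopropylsilyloxy)-4H-chromen-4-one | CC(C)(O)CCc1c(O[Si](C(C)C)(C(C)C)C(C)C)cc(O[Si](C(C)C)(C(C)C)C(C)C)c2c1OC=C(I)C2=O | intermediate
8 | bis-chloromagnesium species: C3-chloromagnesio chromone with the side-chain alcohol as its chloromagnesium alkoxide | CC(C)(O[Mg]Cl)CCc1c(O[Si](C(C)C)(C(C)C)C(C)C)cc(O[Si](C(C)C)(C(C)C)C(C)C)c2c1OC=C([Mg]Cl)C2=O | intermediate (not isolated)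
9 | 8-(3-hydroxy-3-methylbutyl)-4-oxo-5,7-bis(triisopropylsilyloxy)-4H-chromene-3-carboxylic acid | CC(C)(O)CCc1c(O[Si](C(C)C)(C(C)C)C(C)C)cc(O[Si](C(C)C)(C(C)C)C(C)C)c2c1OC=C(C(=O)O)C2=O | intermediate
10 | resorcinol (benzene-1,3-diol) | Oc1cccc(O)c1 | starting material
11 | 3-methylbut-2-enal | CC(C)=CC=O | starting material
12 | 2,2-dimethyl-2H-chromen-7-ol | CC1(C)C=Cc2ccc(O)cc2O1 | intermediate
13 | (2S)-8-(3-hydroxy-3-methylbutyl)-2-(7-hydroxy-2,2-dimethyl-2H-chromen-6-yl)-4-oxo-5,7-bis(triisopropylsilyloxy)chromane-3-carboxylic acid (C3 configuration not defined) | CC(C)(O)CCc1c(O[Si](C(C)C)(C(C)C)C(C)C)cc(O[Si](C(C)C)(C(C)C)C(C)C)c2c1O[C@H](c1cc3c(cc1O)OC(C)(C)C=C3)C(C(=O)O)C2=O | intermediate (not isolated)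
14 | (2S)-8-(3-hydroxy-3-methylbutyl)-2-(7-hydroxy-2,2-dimethyl-2H-chromen-6-yl)-5,7-bis(triisopropylsilyloxy)chroman-4-one | CC(C)(O)CCc1c(O[Si](C(C)C)(C(C)C)C(C)C)cc(O[Si](C(C)C)(C(C)C)C(C)C)c2c1O[C@H](c1cc3c(cc1O)OC(C)(C)C=C3)CC2=O | intermediate
15 | (2S)-5,7-dihydroxy-8-(3-hydroxy-3-methylbutyl)-2-(7-hydroxy-2,2-dimethyl-2H-chromen-6-yl)chroman-4-one | CC(C)(O)CCc1c(O)cc(O)c2c1O[C@H](c1cc3c(cc1O)OC(C)(C)C=C3)CC2=O | target

**Step count and risks**

Total step count: 9. Longest linear sequence: 8 steps (steps 1–6, 8 and 9); step 7 is the one-step side branch.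

Steps most likely to fail:

Step 8 (Proposed new method). The addition may stall because the electron-rich acceptor decarboxylates to the unactivated chromone before the C–C bond forms, the phenol may react through oxygen, or facial selectivity may be low. The fallback uses known chemistry, sets out from 6 and 11 and returns to the route at 15. Mild acid (PPTS, CH2Cl2) should cyclise 6 with loss of dimethylamine to 8-(3-hydroxy-3-methylbutyl)-5,7-bis(triisopropylsilyloxy)-4H-chromen-4-one F1. Commercial 4-bromoresorcinol (Oc1ccc(Br)c(O)c1) and 11 should give, under the conditions of step 7, 6-bromo-2,2-dimethyl-2H-chromen-7-ol F2. This is silylated (TBSCl, imidazole, DMF) to tert-butyl[(6-bromo-2,2-dimethyl-2H-chromen-7-yl)oxy]dimethylsilane F3 and converted by bromine–lithium exchange (n-BuLi, THF, −78 °C), B(OiPr)3 and aqueous work-up into [7-(tert-butyldimethylsilyloxy)-2,2-dimethyl-2H-chromen-6-yl]boronic acid F4. Rhodium-catalysed asymmetric 1,4-addition of F4 to F1 (Hayashi–Miyaura reaction with a chiral diene or bisphosphine ligand, dioxane/H2O), a known way from chromones to enantioenriched 2-arylchroman-4-ones, should give (2S)-2-[7-(tert-butyldimethylsilyloxy)-2,2-dimethyl-2H-chromen-6-yl]-8-(3-hydroxy-3-methylbutyl)-5,7-bis(triisopropylsilyloxy)chroman-4-one F5. Buffered fluoride as in step 9 then removes all three silyl groups to reach 15.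

Step 6. The C3-magnesiated chromone may fragment by β-elimination of the ring aryloxide, or the Grignard reagent may add to the pyranone. The fallback sets out from 7 and returns at 9 without forming a carbanion at C3. Palladium-catalysed reductive carbonylation of the C–I bond (PdCl2(PPh3)2, CO 1 atm, HCO2Na, DMF, 90 °C) should give 8-(3-hydroxy-3-methylbutyl)-4-oxo-5,7-bis(triisopropylsilyloxy)-4H-chromene-3-carbaldehyde F6. Pinnick oxidation (NaClO2, NaH2PO4, 2-methylbut-2-ene, t-BuOH/H2O) then leads to 9.

Step 2. The silylation may not discriminate cleanly between the two chelated ortho-hydroxyl groups, or may stop at the mono-ether. The fallback sets out from 1, returns at 4 and replaces step 1 as well. 1 is bis-silylated first (TIPSCl, imidazole, DMF), where the two ortho-hydroxyls are equivalent, to 1-[2-hydroxy-4,6-bis(triisopropylsilyloxy)phenyl]ethan-1-one F7. Iodination (NIS, MeCN, 0 °C) ortho to the free OH, the other ring C–H being buried between two TIPS ethers, should give 1-[2-hydroxy-3-iodo-4,6-bis(triisopropylsilyloxy)phenyl]ethan-1-one F8. Stille coupling with tributyl(3-methylbut-2-en-1-yl)stannane (Pd(PPh3)4, DMF, 80 °C) then installs the prenyl group to give 4.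

**Further compounds**

F1 | step 8 | 8-(3-hydroxy-3-methylbutyl)-5,7-bis(triisopropylsilyloxy)-4H-chromen-4-one | CC(C)(O)CCc1c(O[Si](C(C)C)(C(C)C)C(C)C)cc(O[Si](C(C)C)(C(C)C)C(C)C)c2c1OC=CC2=O
F2 | step 8 | 6-bromo-2,2-dimethyl-2H-chromen-7-ol | CC1(C)C=Cc2cc(Br)c(O)cc2O1
F3 | step 8 | tert-butyl[(6-bromo-2,2-dimethyl-2H-chromen-7-yl)oxy]dimethylsilane | CC1(C)C=Cc2cc(Br)c(O[Si](C)(C)C(C)(C)C)cc2O1
F4 | step 8 | [7-(tert-butyldimethylsilyloxy)-2,2-dimethyl-2H-chromen-6-yl]boronic acid | CC1(C)C=Cc2cc(B(O)O)c(O[Si](C)(C)C(C)(C)C)cc2O1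
F5 | step 8 | (2S)-2-[7-(tert-butyldimethylsilyloxy)-2,2-dimethyl-2H-chromen-6-yl]-8-(3-hydroxy-3-methylbutyl)-5,7-bis(triisopropylsilyloxy)chroman-4-one | CC(C)(O)CCc1c(O[Si](C(C)C)(C(C)C)C(C)C)cc(O[Si](C(C)C)(C(C)C)C(C)C)c2c1O[C@H](c1cc3c(cc1O[Si](C)(C)C(C)(C)C)OC(C)(C)C=C3)CC2=O
F6 | step 6 | 8-(3-hydroxy-3-methylbutyl)-4-oxo-5,7-bis(triisopropylsilyloxy)-4H-chromene-3-carbaldehyde | CC(C)(O)CCc1c(O[Si](C(C)C)(C(C)C)C(C)C)cc(O[Si](C(C)C)(C(C)C)C(C)C)c2c1OC=C(C=O)C2=O
F7 | step 2 | 1-[2-hydroxy-4,6-bis(triisopropylsilyloxy)phenyl]ethan-1-one | CC(=O)c1c(O)cc(O[Si](C(C)C)(C(C)C)C(C)C)cc1O[Si](C(C)C)(C(C)C)C(C)C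
F8 | step 2 | 1-[2-hydroxy-3-iodo-4,6-bis(triisopropylsilyloxy)phenyl]ethan-1-one | CC(=O)c1c(O[Si](C(C)C)(C(C)C)C(C)C)cc(O[Si](C(C)C)(C(C)C)C(C)C)c(I)c1O
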